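**Retrosynthetic overview**
- Last bond: the CH2 bridge, made by Mannich-type union of a 4-hydroxy-2-pyranone (C-3) with an 8-acyl-5,7-dihydroxychromene (C-6); no ring forms here.
- Chromenyl ketone: made in one flask from a 6-(2-oxoalkyl)-4-hydroxy-2-pyranone by pyranone-to-arene Claisen recyclisation (benzene ring), then condensation with 3-methylbut-2-enal and oxa-6π closure (2H-pyran ring).
- That oxoalkyl pyranone: triacetic acid lactone dianion plus methyl (S)-2-methylbutanoate; the only stereocentre is bought and never made enolisable.
- Pyranone partner: γ-acylation of a β-keto ester dianion, then lactonisation.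
- Ring order: the pyranone of the western half is closed separately; in the eastern half the benzene ring closes first and the 2H-pyran ring second, in the same operation.

Assumption: methyl (S)-2-methylbutanoate is bought as the single enantiomer (otherwise one esterification of commercial (S)-2-methylbutanoic acid); compounds are numbered in the order of the forward steps.

**Step 1**
Reactants: 1 4-hydroxy-6-methyl-2H-pyran-2-one (triacetic acid lactone); 2 methyl (2S)-2-methylbutanoate
Product: 3 4-hydroxy-6-[(3S)-3-methyl-2-oxopentyl]-2H-pyran-2-one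
Conditions: 1 (2.2 equiv), LiN(iPr)2 (4.4 equiv), THF, −78 → −20 °C; then 2 (1.0 equiv), −78 → 0 °C; 2 M HCl
Reagents that add atoms: none
Why: Claisen-type C-acylation of the lateral (6-methyl) carbanion of the pyranone dianion by the ester, run with excess dianion and no free amide base, gives a ketone that is at once deprotonated at the doubly activated CH2, so the purchased (S) centre beside the new ketone is not enolised and no new stereocentre forms.

**Step 2**
Reactants: 3 4-hydroxy-6-[(3S)-3-methyl-2-oxopentyl]-2H-pyran-2-one; 4 3-methylbut-2-enal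
Product: 6 (2S)-1-(5,7-dihydroxy-2,2-dimethyl-2H-chromen-8-yl)-2-methylbutan-1-one, via acylphloroglucinol 5 (not isolated)
Conditions: Mg(OMe)2 (3 equiv), MeOH, 65 °C, 6 h; then 25 °C, AcOH (3 equiv), 4 (1.5 equiv), 25 → 45 °C, 24 h; 1 M HCl
Reagents that add atoms: none
Why: Proposed new method: Mg(OMe)2 deprotonates the CH2 between ring and ketone and the chelated enolate attacks the lactone carbonyl (intramolecular Claisen, the known Mg(OMe)2 pyranone-to-acylphloroglucinol recyclisation) to build the benzene ring, after which the magnesium phenolate, chelated between the ketone oxygen and an ortho oxygen, condenses with the enal at the neighbouring carbon (Knoevenagel type) and closes through that same oxygen by oxa-6π electrocyclisation to build the 2H-pyran ring with its oxygen ortho to the ketone (closest precedent for this second stage: Ca(OH)2/MeOH chromenylation of polyphenols), the (S) centre surviving because enolisation goes to the CH2 before the Claisen step and is suppressed in the phenolate after it.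

**Step 3**
Reactants: 7 methyl 3-oxopentanoate; 8 N-methoxy-N-methylpropanamide
Product: 10 6-ethyl-4-hydroxy-5-methyl-2H-pyran-2-one, via diketo ester 9 (not isolated)
Conditions: 7, LiN(iPr)2 (2.1 equiv), THF, −78 → 0 °C; 8 (1.0 equiv), 0 °C → rt; 1 M HCl; crude 9, DBU (1.5 equiv), toluene, 90 °C; 1 M HCl
Reagents that add atoms: none
Why: Huckin–Weiler γ-acylation of the β-keto ester dianion by the Weinreb amide, followed by DBU-mediated lactonisation through the enol oxygen of the new ketone, is the standard route to 5,6-dialkyl-4-hydroxy-2-pyranones and involves no stereocentre in the product.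

**Step 4**
Reactants: 10 6-ethyl-4-hydroxy-5-methyl-2H-pyran-2-one; 6 (2S)-1-(5,7-dihydroxy-2,2-dimethyl-2H-chromen-8-yl)-2-methylbutan-1-one
Product: 12 6-ethyl-4-hydroxy-3-({5,7-dihydroxy-2,2-dimethyl-8-[(2S)-2-methylbutanoyl]-2H-chromen-6-yl}methyl)-5-methyl-2H-pyran-2-one, via Mannich base 11 (not isolated)
Conditions: 10, CH2=NMe2+ I− (1.05 equiv), CHCl3, 25 °C, 1 h; then 6 (1.0 equiv), 50 °C, 4 h; dilute HCl wash
Reagents that add atoms: Eschenmoser's salt (N,N-dimethylmethylideneammonium iodide), C=[N+](C)C.[I-]
Why: Mannich reaction at C-3, the only nucleophilic carbon of the pyranone, then loss of dimethylamine gives a 3-methylenepyran-2,4-dione that is trapped in a Michael/Friedel–Crafts-type addition by C-6 of 6, its only free aromatic position, under near-neutral conditions that leave the (S) centre and the chromene untouched.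

**Compound list**
1 | 4-hydroxy-6-methyl-2H-pyran-2-one | Cc1cc(O)cc(=O)o1 | starting material
2 | methyl (2S)-2-methylbutanoate | COC(=O)[C@@H](C)CC | starting material
3 | 4-hydroxy-6-[(3S)-3-methyl-2-oxopentyl]-2H-pyran-2-one | O=C(Cc1cc(O)cc(=O)o1)[C@@H](C)CC | intermediate
4 | 3-methylbut-2-enal | CC(C)=CC=O | starting material
5 | (2S)-2-methyl-1-(2,4,6-trihydroxyphenyl)butan-1-one | O=C(c1c(O)cc(O)cc1O)[C@@H](C)CC | intermediate
6 | (2S)-1-(5,7-dihydroxy-2,2-dimethyl-2H-chromen-8-yl)-2-methylbutan-1-one | O=C(c1c(O)cc(O)c2C=CC(C)(C)Oc12)[C@@H](C)CC | intermediate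
7 | methyl 3-oxopentanoate | CCC(=O)CC(=O)OC | starting material
8 | N-methoxy-N-methylpropanamide | CCC(=O)N(C)OC | starting material
9 | methyl 4-methyl-3,5-dioxoheptanoate (racemic, enolisable centre) | CCC(=O)C(C)C(=O)CC(=O)OC | intermediate
10 | 6-ethyl-4-hydroxy-5-methyl-2H-pyran-2-one | CCc1oc(=O)cc(O)c1C | intermediate
11 | 3-[(dimethylamino)methyl]-6-ethyl-4-hydroxy-5-methyl-2H-pyran-2-one (formed as its hydroiodide) | CCc1oc(=O)c(CN(C)C)c(O)c1C | intermediate
12 | 6-ethyl-4-hydroxy-3-({5,7-dihydroxy-2,2-dimethyl-8-[(2S)-2-methylbutanoyl]-2H-chromen-6-yl}methyl)-5-methyl-2H-pyran-2-one | CCc1oc(=O)c(Cc2c(O)c3c(c(C(=O)[C@@H](C)CC)c2O)OC(C)(C)C=C3)c(O)c1C | target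

**Totals**
Total steps: 4. Longest linear sequence: 3 (steps 1, 2, 4); step 3 is the convergent branch.

**Steps most likely to fail**

Step 2 is the most exposed. Three things can go wrong: the aldol mode of recyclisation (giving a resorcylate ester instead of 5), closure of the pyran ring through the para oxygen (giving the 6-acyl chromene isomer), and double chromenylation. The regiochemical preference claimed for the magnesium chelate is an argument, not a measured result, so the isomer must be confirmed by HMBC/NOE and the minor one removed by chromatography. Fallback: set out from 3, run only the Mg(OMe)2 recyclisation and isolate 5. Protect the para hydroxyl, the most acidic and the only non-chelatable one, as the methoxymethyl ether (2S)-1-[2,6-dihydroxy-4-(methoxymethoxy)phenyl]-2-methylbutan-1-one F1 (MOMCl 1.05 equiv, iPr2NEt, CH2Cl2, 0 °C). Chromenylate F1 with 4 (ethylenediammonium diacetate cat., toluene, 100 °C); the two remaining hydroxyls are both ortho to the ketone and equivalent by symmetry, so only (2S)-1-[7-hydroxy-5-(methoxymethoxy)-2,2-dimethyl-2H-chromen-8-yl]-2-methylbutan-1-one F2 can form. Cleave the acetal (HCl, MeOH, 40 °C) and the route is rejoined at 6.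

Step 1 can fail through low conversion of the poorly soluble dianion, O-acylation, or partial loss of ee if the ester is enolised. Fallback: set out from 2 and drop the pyranone precursor altogether. Saponify 2 (LiOH, THF/H2O, 0 °C) to (2S)-2-methylbutanoic acid F3 and convert it to (2S)-2-methylbutanoyl chloride F4 ((COCl)2, cat. DMF, CH2Cl2). Friedel–Crafts C-acylation of commercial benzene-1,3,5-triol (AlCl3, CH2Cl2/PhNO2, 0 → 25 °C) then gives the ketone directly, with ee checked by chiral HPLC. The route is rejoined at 5, which is taken on through the second stage of step 2 or through F1 and F2.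

Step 4 can fail through exchange of the methylene bridge (giving the bis-pyranone and the bis-chromenyl methane) or through sluggish attack by the hindered, chelated chromene. Fallback: set out from 6 and reverse the roles of the partners. Treat 6 with CH2=NMe2+ I− (CH2Cl2, 25 °C) and isolate the phenolic Mannich base (2S)-1-{6-[(dimethylamino)methyl]-5,7-dihydroxy-2,2-dimethyl-2H-chromen-8-yl}-2-methylbutan-1-one F5. Heat F5 with 10 (1.5 equiv, dioxane, 80 °C) so that the ortho-quinone methide derived from the chromene is trapped by the pyranone C-3. The route is rejoined at 12.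

**Further compounds**
F1 | step 2 | (2S)-1-[2,6-dihydroxy-4-(methoxymethoxy)phenyl]-2-methylbutan-1-one | O=C(c1c(O)cc(OCOC)cc1O)[C@@H](C)CC
F2 | step 2 | (2S)-1-[7-hydroxy-5-(methoxymethoxy)-2,2-dimethyl-2H-chromen-8-yl]-2-methylbutan-1-one | O=C(c1c(O)cc(OCOC)c2C=CC(C)(C)Oc12)[C@@H](C)CC
F3 | step 1 | (2S)-2-methylbutanoic acid | OC(=O)[C@@H](C)CC
F4 | step 1 | (2S)-2-methylbutanoyl chloride | ClC(=O)[C@@H](C)CC
F5 | step 4 | (2S)-1-{6-[(dimethylamino)methyl]-5,7-dihydroxy-2,2-dimethyl-2H-chromen-8-yl}-2-methylbutan-1-one | O=C(c1c(O)c(CN(C)C)c(O)c2C=CC(C)(C)Oc12)[C@@H](C)CC
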